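The synthesis rests on a two-carbon ring expansion that exploits the 1,3-placed oxygens on C1 and C3 of the seven-membered ring (ring B), which flank the C2 methylene next to the quaternary carbon C4. Dichloroketene adds across the C1=C4 bond of a cis-fused hydrindanone methyl enol ether; this single cycloaddition forms C1–C2 and C3–C4 and leaves a temporary C1–C4 bond in a cyclobutanone. Dechlorination and acid-mediated cleavage of that bond release ring B as a vinylogous ester with C1 and C3 differentiated, whose enolate at C4 later closes the cyclobutane. The precursor is a bicyclo[4.3.0]nonene enol ether that holds no seven-membered ring.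

Key step: step 8

Remark: atom labels follow the target throughout: C1 = CH(O-angelate), C2 = CH2, C3 = CH(O-tiglate), C4 = quaternary C–CH3, C5 = cyclobutane CH next to the ketone C6, C7 = vinylic CH, C8 = vinylic C–CH3, C9 = cyclobutane CH next to C8, C10 = cyclobutane CH next to C11 = C(CH3)2. TIPS = triisopropylsilyl, Ms = methanesulfonyl.
Remark: the enantiomer of the oxazaborolidine in step 2 is taken that gives adduct 4 as drawn; the mirror-image catalyst would give the antipode.

Step 1
Reactants: 1 3-methylbut-2-enal
Product: 2 (E)-3-methyl-1-(triisopropylsilyloxy)buta-1,3-diene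
Conditions: TIPSOTf, Et3N, Et2O, 0 to 25 °C
Reagents that add atoms: triisopropylsilyl triflate CC(C)[Si](OS(=O)(=O)C(F)(F)F)(C(C)C)C(C)C
Why: Silyl dienol ether formation: O-silylation of the enal and γ-deprotonation should give the (E)-1-silyloxy diene.

Step 2
Reactants: 2 (E)-3-methyl-1-(triisopropylsilyloxy)buta-1,3-diene; 3 4,4-dimethylcyclopent-2-en-1-one
Product: 4 cis-fused hexahydroindenone (ketone at C4)
Conditions: (R)-3,3-diphenyl-1-(o-tolyl)tetrahydro-1H,3H-pyrrolo[1,2-c][1,3,2]oxazaborole (20 mol%), HNTf2 (20 mol%), CH2Cl2, −78 to −20 °C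
Reagents that add atoms: none
Why: Catalytic enantioselective Diels–Alder reaction: the silyloxy terminus C6 bonds to the enone α-carbon C5 and the unsubstituted terminus C9 to the hindered β-carbon C10 (both donor groups direct alike), suprafacial addition gives the cis ring fusion, the endo transition state places the silyloxy group cis to C4, and the chiral Lewis acid selects the enone face that fixes C5 and C10.

Step 3
Reactants: 4 cis-fused hexahydroindenone
Product: 5 enol triflate (C4–OTf, C1=C4)
Conditions: LiN(iPr)2, THF, −78 °C; then PhNTf2, −78 to 0 °C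
Reagents that add atoms: N-phenyl-bis(trifluoromethanesulfonimide) O=S(=O)(N(c1ccccc1)S(=O)(=O)C(F)(F)F)C(F)(F)F
Why: Enol triflate formation: kinetic deprotonation should take a proton from the C1 methylene rather than the ring-fusion methine C5–H, and O-triflation fixes the position of the later alkene.

Step 4
Reactants: 5 enol triflate
Product: 6 methyl diene (C1=C4 bearing CH3 on C4)
Conditions: MeMgBr, Fe(acac)3 (5 mol%), THF/N-methylpyrrolidone, −30 °C
Reagents that add atoms: methylmagnesium bromide C[Mg]Br
Why: Iron-catalysed Kumada-type cross-coupling of the alkenyl triflate with the methyl Grignard reagent installs the C4 methyl group without moving the double bond.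

Step 5
Reactants: 6 methyl diene
Product: 8 C1 alcohol, via alkylborane 7 (not isolated)
Conditions: BH3·THF (1.0 equiv), THF, 0 °C; then NaOH, H2O2, 0 to 25 °C
Reagents that add atoms: hydrogen peroxide OO
Why: Hydroboration–oxidation: boron should add to the less substituted C1 of the strained cyclopentene from the convex face, while the C7=C8 alkene in the six-membered ring is slower next to the bulky allylic silyl ether; both new centres are erased or equilibrated later.

Step 6
Reactants: 8 C1 alcohol
Product: 9 C1 ketone
Conditions: Dess–Martin periodinane, CH2Cl2, 25 °C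
Reagents that add atoms: none
Why: Dess–Martin oxidation completes a 1,2-carbonyl transposition with methylation and gives a ketone whose only enolisable position is C4.

Step 7
Reactants: 9 C1 ketone
Product: 10 methyl enol ether (C1(OCH3)=C4)
Conditions: KN(SiMe3)2, THF/DMPU, −78 °C; then Me3OBF4, −78 to 0 °C
Reagents that add atoms: trimethyloxonium tetrafluoroborate C[O+](C)C.F[B-](F)(F)F
Why: Enolate O-alkylation: C11 is quaternary, so only the C1=C4 enolate can form, and the hard oxonium salt with a potassium counter-ion in a dipolar medium should alkylate this hindered, fully substituted enolate on oxygen.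

Step 8
Reactants: 10 methyl enol ether
Product: 11 dichlorocyclobutanone (four-membered ring C1–C2–C3–C4)
Conditions: Cl2CHCOCl (slow addition), Et3N, hexane, 25 °C
Reagents that add atoms: dichloroacetyl chloride O=C(Cl)C(Cl)Cl
Why: Triethylamine dehydrochlorinates the acid chloride to dichloroketene, which adds to the enol ether in an asynchronous [2+2] cycloaddition: the nucleophilic C4 attacks the ketene carbonyl carbon (bond C3–C4) and the C1 oxocarbenium is captured by the dichloro-enolate carbon (bond C1–C2). The closest known reaction is the dichloroketene/enol ether cycloaddition used for the two-carbon ring expansion of cyclopentanones to cycloheptane-1,3-diones. The four-membered ring closes in the [2+2] mode by collapse of the 1,4-zwitterion (formally 4-exo) and gives a bicyclo[3.2.0] unit fused to the cyclohexene. The new centres C1 and C4 are necessarily cis (suprafacial addition) and should form on the convex face, but both are erased in steps 9 and 12, so no facial selectivity is needed. The step needs regioselectivity, which the polarisation of the enol ether secures (C4 to the ketene C=O, C1 to CCl2), and chemoselectivity over the C7=C8 alkene, which is far less nucleophilic and shielded by the allylic silyl ether.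

Step 9
Reactants: 11 dichlorocyclobutanone
Product: 13 ring-expanded β-methoxy enone (bicyclic vinylogous ester), via dechlorinated cyclobutanone 12 (not isolated)
Conditions: Zn dust, AcOH, 25 °C; then 60 °C
Reagents that add atoms: none
Why: Reductive dechlorination, then retro-aldol-type opening of the β-methoxy cyclobutanone: the C1–C4 bond cleaves with push from the methoxy group, and the C1 oxocarbenium can lose a proton only from C2, so ring B should form as the β-methoxy enone with C1 and C3 differentiated (C4 epimers are of no consequence).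

Step 10
Reactants: 13 bicyclic vinylogous ester
Product: 14 C9 allylic alcohol
Conditions: SeO2 (0.5 equiv), t-BuOOH, CH2Cl2, 25 °C
Reagents that add atoms: tert-butyl hydroperoxide CC(C)(C)OO
Why: SeO2 allylic hydroxylation (ene reaction, then [2,3]-sigmatropic shift) should occur at the ring CH2 C9 on the more substituted end of the alkene and deliver oxygen to the convex face, cis to H-10 and opposite to ring B.

Step 11
Reactants: 14 C9 allylic alcohol
Product: 15 C9 allylic mesylate
Conditions: Ms2O, 2,6-lutidine, CH2Cl2, −20 °C (used crude)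
Reagents that add atoms: methanesulfonic anhydride CS(=O)(=O)OS(C)(=O)=O
Why: Sulfonylation with retention at C9; chloride-free conditions avoid allylic chloride formation and allylic transposition.

Step 12
Reactants: 15 C9 allylic mesylate
Product: 16 tricyclic vinylogous ester (cyclobutane closed)
Conditions: LiN(iPr)2 (1.2 equiv), THF, −78 to 0 °C
Reagents that add atoms: none
Why: Stork–Danheiser α′-deprotonation gives the only possible enolate (at C4; the γ-carbon C11 is quaternary), which should displace the allylic mesylate in an intramolecular 4-exo-tet alkylation with inversion at C9; the tether lets C4 reach C9 only from the face of ring B, so C4 and C9 form with the cis-1,3 relationship of the cage.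

Step 13
Reactants: 16 tricyclic vinylogous ester
Product: 18 β-hydroxy ketone (C3–OH, C1=O), via C3 allylic alcohol 17 (not isolated)
Conditions: iBu2AlH, CH2Cl2, −78 °C; then 5% aq. oxalic acid, THF, 0 °C
Reagents that add atoms: water O
Why: 1,2-Reduction of the vinylogous ester carbonyl (first stage of a Stork–Danheiser sequence) should occur from the face remote from C5 and its silyloxy-bearing neighbour C6, and mild enol ether hydrolysis through C2 protonation should stop at the β-hydroxy ketone before dehydration.

Step 14
Reactants: 18 β-hydroxy ketone; 19 (E)-2-methylbut-2-enal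
Product: 20 C3 tiglate C1 alcohol
Conditions: 19 (4 equiv), SmI2 (30 mol%), THF, −10 °C
Reagents that add atoms: none
Why: Evans–Tishchenko reaction: the samarium-bound hemiacetal from the C3 hydroxyl and the aldehyde transfers hydride to the C1 ketone through a six-membered transition state, which should give the 1,3-anti (trans) relationship, leave the tiglate on O-3 and free the C1 hydroxyl.

Step 15
Reactants: 20 C3 tiglate C1 alcohol; 21 (Z)-2-methylbut-2-enoic acid
Product: 23 C1 angelate C3 tiglate silyl ether, via mixed anhydride 22 (not isolated)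
Conditions: 21, 2,4,6-trichlorobenzoyl chloride, Et3N, toluene, 25 °C; then 20, 80 °C
Reagents that add atoms: none
Why: Yamaguchi esterification through the mixed anhydride should acylate the hindered C1 hydroxyl; leaving out a nucleophilic amine catalyst limits isomerisation of the angelate to the tiglate.

Step 16
Reactants: 23 C1 angelate C3 tiglate silyl ether
Product: 24 C6 allylic alcohol
Conditions: HF·pyridine, THF/pyridine, 0 to 25 °C
Reagents that add atoms: none
Why: Fluoride-mediated desilylation under mildly acidic conditions should neither isomerise the angelate nor promote acyl migration.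

Step 17
Reactants: 24 C6 allylic alcohol
Product: 25 target (CNP0236543.4)
Conditions: Dess–Martin periodinane, pyridine, CH2Cl2, 0 to 25 °C
Reagents that add atoms: none
Why: Dess–Martin oxidation of the allylic alcohol gives the enone; C6 loses its stereocentre and the target is reached.

Compound list
1 | 3-methylbut-2-enal | CC(C)=CC=O | starting material
2 | (E)-3-methyl-1-(triisopropylsilyloxy)buta-1,3-diene | C=C(C)/C=C/O[Si](C(C)C)(C(C)C)C(C)C | intermediate
3 | 4,4-dimethylcyclopent-2-en-1-one | O=C1C=CC(C)(C)C1 | starting material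
4 | 3,3,5-trimethyl-7-(triisopropylsilyloxy)-2,3,3a,4,7,7a-hexahydro-1H-inden-1-one, cis-fused (H-5/H-10 cis), silyloxy group cis to C4 | O=C1CC(C)(C)[C@H]2CC(C)=C[C@@H](O[Si](C(C)C)(C(C)C)C(C)C)[C@@H]12 | intermediate
5 | enol triflate of 4 (C4–OTf, C1=C4) | O=S(=O)(OC1=CC(C)(C)[C@H]2CC(C)=C[C@@H](O[Si](C(C)C)(C(C)C)C(C)C)[C@@H]12)C(F)(F)F | intermediate
6 | 1,1,3,6-tetramethyl-4-(triisopropylsilyloxy)-3a,4,7,7a-tetrahydro-1H-indene (C1=C4 and C7=C8 alkenes) | CC1=CC(C)(C)[C@H]2CC(C)=C[C@@H](O[Si](C(C)C)(C(C)C)C(C)C)[C@@H]12 | intermediate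
7 | alkylborane (BH2 on C1, H on C4, both on the convex face) | C[C@H]1[C@H](B)C(C)(C)[C@H]2CC(C)=C[C@@H](O[Si](C(C)C)(C(C)C)C(C)C)[C@@H]12 | intermediate
8 | C1 alcohol (OH on C1 and H on C4 on the convex face) | C[C@H]1[C@H](O)C(C)(C)[C@H]2CC(C)=C[C@@H](O[Si](C(C)C)(C(C)C)C(C)C)[C@@H]12 | intermediate
9 | C1 ketone, 2,2,5-trimethylcyclopentanone cis-fused to the silyloxy cyclohexene (C4 epimerisable) | C[C@H]1C(=O)C(C)(C)[C@H]2CC(C)=C[C@@H](O[Si](C(C)C)(C(C)C)C(C)C)[C@@H]12 | intermediate
10 | methyl enol ether, C1(OCH3)=C4(CH3) | COC1=C(C)[C@@H]2[C@H](O[Si](C(C)C)(C(C)C)C(C)C)C=C(C)C[C@@H]2C1(C)C | intermediate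
11 | dichlorocyclobutanone: C1(OCH3)–C2Cl2–C3(=O)–C4(CH3) ring cis-fused on the convex face | CO[C@]12C(Cl)(Cl)C(=O)[C@@]1(C)[C@@H]3[C@H](O[Si](C(C)C)(C(C)C)C(C)C)C=C(C)C[C@@H]3C2(C)C | intermediate
12 | dechlorinated cyclobutanone | CO[C@]12CC(=O)[C@@]1(C)[C@@H]3[C@H](O[Si](C(C)C)(C(C)C)C(C)C)C=C(C)C[C@@H]3C2(C)C | intermediate
13 | ring-expanded β-methoxy enone, C1(OCH3)=C2–C3(=O), cis-fused to the cyclohexene (C4 epimers) | COC1=CC(=O)C(C)[C@@H]2[C@H](O[Si](C(C)C)(C(C)C)C(C)C)C=C(C)C[C@@H]2C1(C)C | intermediate
14 | C9 allylic alcohol of 13 (OH cis to H-10) | COC1=CC(=O)C(C)[C@@H]2[C@H](O[Si](C(C)C)(C(C)C)C(C)C)C=C(C)[C@@H](O)[C@@H]2C1(C)C | intermediate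
15 | C9 allylic mesylate | COC1=CC(=O)C(C)[C@@H]2[C@H](O[Si](C(C)C)(C(C)C)C(C)C)C=C(C)[C@@H](OS(C)(=O)=O)[C@@H]2C1(C)C | intermediate
16 | tricyclic vinylogous ester (C4–C9 bond closed, C6–OTIPS) | COC1=CC(=O)[C@@]2(C)[C@@H]3[C@H](O[Si](C(C)C)(C(C)C)C(C)C)C=C(C)[C@H]2[C@@H]3C1(C)C | intermediate
17 | C3 allylic alcohol with the C1 methyl enol ether | COC1=C[C@@H](O)[C@@]2(C)[C@@H]3[C@H](O[Si](C(C)C)(C(C)C)C(C)C)C=C(C)[C@H]2[C@@H]3C1(C)C | intermediate
18 | β-hydroxy ketone (C3–OH, C1=O) | O=C1C[C@@H](O)[C@@]2(C)[C@@H]3[C@H](O[Si](C(C)C)(C(C)C)C(C)C)C=C(C)[C@H]2[C@@H]3C1(C)C | intermediate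
19 | (E)-2-methylbut-2-enal | O=C/C(C)=C/C | starting material
20 | C3 tiglate, C1 alcohol (trans-1,3) | O[C@@H]1C[C@@H](OC(=O)/C(C)=C/C)[C@@]2(C)[C@@H]3[C@H](O[Si](C(C)C)(C(C)C)C(C)C)C=C(C)[C@H]2[C@@H]3C1(C)C | intermediate
21 | (Z)-2-methylbut-2-enoic acid (angelic acid) | C/C=C(/C)C(=O)O | starting material
22 | angelic 2,4,6-trichlorobenzoic anhydride | C/C=C(/C)C(=O)OC(=O)c1c(Cl)cc(Cl)cc1Cl | intermediate
23 | C1 angelate, C3 tiglate, C6 silyl ether | C/C=C(/C)C(=O)O[C@@H]1C[C@@H](OC(=O)/C(C)=C/C)[C@@]2(C)[C@@H]3[C@H](O[Si](C(C)C)(C(C)C)C(C)C)C=C(C)[C@H]2[C@@H]3C1(C)C | intermediate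
24 | C1 angelate, C3 tiglate, C6 allylic alcohol | C/C=C(/C)C(=O)O[C@@H]1C[C@@H](OC(=O)/C(C)=C/C)[C@@]2(C)[C@@H]3[C@H](O)C=C(C)[C@H]2[C@@H]3C1(C)C | intermediate
25 | target CNP0236543.4 | C/C=C(/C)C(=O)O[C@@H]1C[C@@H](OC(=O)/C(C)=C/C)[C@@]2(C)[C@@H]3C(=O)C=C(C)[C@H]2[C@@H]3C1(C)C | target

Total step count: 17. Longest linear sequence: 17 steps (1 to 25; enone 3 enters at step 2).

Steps most likely to fail

Step 12. The strained 4-exo closure may be outrun by O-alkylation of the enolate, by attack at the other allylic terminus C7, or by decomposition of the labile allylic sulfonate. The fallback sets out from 14 and replaces the basic displacement by a Lewis acid-mediated alkylation of a silyl enol ether. Benzoyl chloride in pyridine should give the allylic benzoate F2. LiN(iPr)2 and tert-butyldimethylsilyl chloride in THF/DMPU at −78 °C should then give the 2-silyloxy diene F3. ZnCl2 or BF3·OEt2 in CH2Cl2 at −78 °C should ionise the benzoate, and the allyl cation, whose charge sits mainly at C9 away from the silyloxy-bearing C6, should be captured by C4 from the face of ring B. The route is rejoined at 16.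

Step 8. Ring closure at the fully substituted enol ether creates three contiguous fully substituted carbons (C11, C1, C4) and may be so slow that ketene oligomerisation or simple C-acylation without closure takes over. The fallback sets out from 10 and uses a keteniminium salt in place of the ketene. N,N-Dimethylacetamide, triflic anhydride and 2,4,6-collidine in 1,2-dichloroethane generate the keteniminium triflate, a stronger and smaller electrophile, whose [2+2] cycloaddition should give the cyclobutaniminium triflate F1. Hydrolysis with aqueous NaHCO3 should give the chlorine-free cyclobutanone 12 directly, where the route is rejoined (warm acetic acid then gives 13).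

Step 13. Hydride delivery to C3 may show poor facial selectivity, because the two faces of ring B differ only through the remote substituents on C5 and C9, and acid may remove the C3 hydroxyl by elimination during enol ether hydrolysis. The fallback sets out from 16 and relies on reagent control. Aqueous HCl in THF should hydrolyse the enol ether to the tricyclic 1,3-dione F4. (S)-1-Methyl-3,3-diphenyltetrahydro-1H,3H-pyrrolo[1,2-c][1,3,2]oxazaborole with BH3·SMe2 (CBS reduction; each ketone has a quaternary and a methylene neighbour) should give the trans-1,3-diol F5. Tigloyl chloride (1 equiv) with 4-(dimethylamino)pyridine in pyridine at 0 °C should acylate the less hindered C3 hydroxyl, whose neighbour C4 is tied back in the cyclobutane. The route is rejoined at 20, so step 14 is bypassed as well.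

Further compounds
F1 | step 8 | cyclobutaniminium triflate (C3=N+(CH3)2 analogue of 12) | CO[C@]12CC(=[N+](C)C)[C@@]1(C)[C@@H]3[C@H](O[Si](C(C)C)(C(C)C)C(C)C)C=C(C)C[C@@H]3C2(C)C.[O-]S(=O)(=O)C(F)(F)F
F2 | step 12 | C9 allylic benzoate of 14 | COC1=CC(=O)C(C)[C@@H]2[C@H](O[Si](C(C)C)(C(C)C)C(C)C)C=C(C)[C@@H](OC(=O)c3ccccc3)[C@@H]2C1(C)C
F3 | step 12 | 2-silyloxy diene, C3(OSi(CH3)2C(CH3)3)=C4, with the C9 benzoate | COC1=CC(O[Si](C)(C)C(C)(C)C)=C(C)[C@@H]2[C@H](O[Si](C(C)C)(C(C)C)C(C)C)C=C(C)[C@@H](OC(=O)c3ccccc3)[C@@H]2C1(C)C
F4 | step 13 | tricyclic 1,3-dione (C1=O, C3=O) | O=C1CC(=O)[C@@]2(C)[C@@H]3[C@H](O[Si](C(C)C)(C(C)C)C(C)C)C=C(C)[C@H]2[C@@H]3C1(C)C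
F5 | step 13 | tricyclic trans-1,3-diol (C1–OH, C3–OH) | O[C@@H]1C[C@@H](O)[C@@]2(C)[C@@H]3[C@H](O[Si](C(C)C)(C(C)C)C(C)C)C=C(C)[C@H]2[C@@H]3C1(C)C
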